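Locants: C1 ester carbon, C2 CHMe, C3 and C6 the O-bearing dioxane carbons, C7–C8 linker, C9 carbinol, C10 C(=CH2), C11–C13 ring CH2, C14 CMe2.
Endgame: the 1,2-dioxane is closed last. C3–O comes from SN2 inversion of a syn-aldol carbinol by hydroperoxide, and C6–O from 6-endo cycloperoxymercuration of a (Z)-C5=C6 alkene. The C6 methyl comes from directed carbomagnesiation, and C4–C5 from a terminal alkyne plus a terminal epoxide.
Key disconnection: cutting C11–C12 and C13–C14 removes the unsubstituted C12–C13 ethano bridge as phenyl vinyl sulfone. The remainder is reconnected C6–C14 to a 2,2-dimethylcyclopentane-1,3-diol that carries a 2-(sulfonylmethyl)vinyl group on C9.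
Enabling feature: quaternary C14 lies 1,5 to oxygen-bearing C6 through C9–C8–C7, so a temporary C6–C14 bond gives the skeleton of a purchasable dione. C10(=CH2)–C11H2 next to C9 is the footprint of an allyl transfer. An alkoxyl radical on O6 can therefore open the five-membered ring, insert two carbons and close the six-membered ring.
Ring order: cyclopentane (bought, desymmetrised, relays chirality from C6 to C9, opened in step 5), then cyclohexane (step 5), then 1,2-dioxane (step 15).
Key step: step 5

Assumption: the (R,R)-catalyst is taken to give the (3R)-hydroxy ketone and the vinyllithium to add anti to the silyloxy group. If either sense is opposite, the mirror-image catalyst in step 1 corrects the series, because the carbinol centre made in step 1 is erased in step 5.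

Step 1
Reactants: 1 2,2-dimethylcyclopentane-1,3-dione
Product: 2 (3R)-3-hydroxy-2,2-dimethylcyclopentan-1-one
Conditions: RuCl(p-cymene)[(R,R)-TsDPEN] (1 mol %), HCO2H/Et3N (5:2), CH2Cl2, rt, stopped at monoreduction
Reagents that add atoms: none
Why: Noyori–Ikariya asymmetric transfer hydrogenation desymmetrises the prochiral 2,2-disubstituted 1,3-diketone by reducing one of the two homotopic carbonyls, which sets the relay stereocentre C6 under catalyst control.

Step 2
Reactants: 2 (3R)-3-hydroxy-2,2-dimethylcyclopentan-1-one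
Product: 3 (3R)-2,2-dimethyl-3-(trimethylsilyloxy)cyclopentan-1-one
Conditions: TMSCl, imidazole, CH2Cl2, 0 °C
Reagents that add atoms: chlorotrimethylsilane, C[Si](C)(C)Cl
Why: Standard silylation of a secondary alcohol masks O6 against the organolithium with a small, labile group and adds steric bias to one ring face.

Step 3
Reactants: 3 (3R)-2,2-dimethyl-3-(trimethylsilyloxy)cyclopentan-1-one; 4 (2-bromoprop-2-en-1-yl)trimethylsilane
Product: 8 (1R,3S)-2,2-dimethyl-3-(triethylsilyloxy)-3-[3-(trimethylsilyl)prop-1-en-2-yl]cyclopentan-1-ol, via vinyllithium 5 (not isolated), via lithium alkoxide 6 (not isolated), via bis-silyl ether 7 (not isolated)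
Conditions: 4, t-BuLi (2 equiv), Et2O, −78 °C; 3, −78 °C; TESOTf, −78 to 0 °C; then citric acid (cat.), MeOH, 0 °C; minor diastereomer removed by chromatography
Reagents that add atoms: triethylsilyl trifluoromethanesulfonate, CC[Si](CC)(CC)OS(=O)(=O)C(F)(F)F
Why: 1,2-Addition of a vinyllithium (bromine–lithium exchange) to the α-quaternary cyclopentanone from the face anti to the silyloxy group sets the tertiary carbinol C9, the hindered alkoxide is capped in situ as its TES ether, and mild acid methanolysis removes only the far more labile secondary TMS ether.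

Step 4
Reactants: 8 (1R,3S)-2,2-dimethyl-3-(triethylsilyloxy)-3-[3-(trimethylsilyl)prop-1-en-2-yl]cyclopentan-1-ol
Product: 9 (1R,3S)-2,2-dimethyl-3-[3-(phenylsulfonyl)prop-1-en-2-yl]-3-(triethylsilyloxy)cyclopentan-1-ol
Conditions: PhSO2Cl, Ru(bpy)3Cl2 (1 mol %), MeCN, blue LEDs, rt
Reagents that add atoms: benzenesulfonyl chloride, O=S(=O)(Cl)c1ccccc1
Why: In this desilylative radical sulfonylation of an allylsilane (addition–elimination), the sulfonyl radical adds to the CH2 terminus and the β-silyl radical is oxidised and loses Me3SiCl, which should give the transposed, constitutionally identical allyl sulfone without touching either stereocentre.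

Step 5
Reactants: 9 (1R,3S)-2,2-dimethyl-3-[3-(phenylsulfonyl)prop-1-en-2-yl]-3-(triethylsilyloxy)cyclopentan-1-ol; 10 phenyl vinyl sulfone
Product: 11 3-[(1S)-2,2-dimethyl-6-methylidene-4-(phenylsulfonyl)-1-(triethylsilyloxy)cyclohexyl]propanal (both epimers at the sulfonyl-bearing carbon)
Conditions: (n-Bu4N)2CeCl6 (5 mol %), 10 (4 equiv), 2,4,6-collidine (1.2 equiv), MeCN (0.02 M in 9), 400 nm LEDs, Ar, rt
Reagents that add atoms: none
Why: Proposed new method: photolysis (ligand-to-metal charge transfer) of the tetravalent cerium alkoxide of the only free hydroxyl of 9 should give the O6 alkoxyl radical, whose β-scission cleaves the cyclopentane bond C6–C14 rather than C6–C7, because only that path releases a tertiary radical, and so unmasks the C6 aldehyde. The nucleophilic tertiary radical adds to the CH2 terminus of electron-poor 10 (Giese addition, bond C13–C14, quaternary carbon made), since attack on its own allyl unit would need a three- or four-membered transition state. The electrophilic α-sulfonyl radical at C12 then closes the cyclohexane 6-endo-trig on the CH2 terminus of the 2-substituted allyl sulfone (bond C11–C12), 5-exo attack being hindered by fully substituted C10; β-scission of the phenylsulfonyl radical leaves the exocyclic methylene, and that radical reoxidises trivalent cerium, so the cycle is redox neutral. The closest known reaction types are cerium-photocatalysed ring-opening Giese alkylation and formal cycloaddition of cycloalkanols, alkoxyl-radical β-scission followed by allylation with allyl sulfones, and three-component alkyl radical/acceptor/allyl-transfer couplings. No bond to C9 is touched, so its configuration is carried over while the relay centre C6 is erased, and the new centre C12 forms without control and is deleted in step 7. The step needs chemoselective O-radical formation (secured by the TES ether on O9), polarity-ordered additions (nucleophilic, then electrophilic radical), and dilution of 9 against excess 10 to suppress intermolecular allyl transfer.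

Step 6
Reactants: 11 3-[(1S)-2,2-dimethyl-6-methylidene-4-(phenylsulfonyl)-1-(triethylsilyloxy)cyclohexyl]propanal
Product: 12 {[(1S)-1-(but-3-yn-1-yl)-2,2-dimethyl-6-methylidene-4-(phenylsulfonyl)cyclohexyl]oxy}triethylsilane
Conditions: dimethyl (1-diazo-2-oxopropyl)phosphonate, K2CO3, MeOH, 0 °C to rt
Reagents that add atoms: dimethyl (1-diazo-2-oxopropyl)phosphonate, CC(=O)C(=[N+]=[N-])P(=O)(OC)OC
Why: Ohira–Bestmann (Seyferth–Gilbert) homologation turns the unmasked aldehyde into the terminal alkyne (adds C5) under carbonate conditions that leave the TES ether, the alkene and C9 untouched.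

Step 7
Reactants: 12 {[(1S)-1-(but-3-yn-1-yl)-2,2-dimethyl-6-methylidene-4-(phenylsulfonyl)cyclohexyl]oxy}triethylsilane
Product: 13 {[(1S)-1-(but-3-yn-1-yl)-2,2-dimethyl-6-methylidenecyclohexyl]oxy}triethylsilane
Conditions: Mg turnings, MeOH, rt to 40 °C
Reagents that add atoms: none
Why: Reductive desulfonylation by electron transfer from magnesium in methanol removes the activating group at C12 together with its stereocentre, the isolated alkene, the alkyne and the silyl ether being inert.

Step 8
Reactants: 14 (4S)-4-benzyl-3-propanoyl-1,3-oxazolidin-2-one; 15 chloroacetaldehyde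
Product: 17 (4S)-4-benzyl-3-[(2S,3S)-4-chloro-3-hydroxy-2-methylbutanoyl]-1,3-oxazolidin-2-one, via boron enolate 16 (not isolated)
Conditions: Bu2BOTf, Et3N, CH2Cl2, −78 to 0 °C; 15 (anhydrous, freshly distilled), −78 °C; then pH 7 buffer, MeOH, 30% H2O2, 0 °C
Reagents that add atoms: none
Why: In this Evans syn aldol the (Z)-boron enolate reacts through a closed Zimmerman–Traxler transition state on the face opposite the benzyl group, which sets C2 and the syn C3 carbinol.

Step 9
Reactants: 17 (4S)-4-benzyl-3-[(2S,3S)-4-chloro-3-hydroxy-2-methylbutanoyl]-1,3-oxazolidin-2-one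
Product: 18 (2R,3S)-4-chloro-2-methylbutane-1,3-diol
Conditions: LiBH4, MeOH (1 equiv), Et2O, 0 °C
Reagents that add atoms: none
Why: Reductive cleavage of the imide with LiBH4 releases the auxiliary and gives the primary alcohol without epimerising C2 or touching the C–Cl bond.

Step 10
Reactants: 18 (2R,3S)-4-chloro-2-methylbutane-1,3-diol
Product: 20 tert-butyl(dimethyl){(2R)-2-[(2S)-oxiran-2-yl]propoxy}silane, via sodium epoxy alkoxide 19 (not isolated)
Conditions: NaH (2.2 equiv), THF, 0 °C; then TBSCl, 0 °C to rt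
Reagents that add atoms: tert-butylchlorodimethylsilane, CC(C)(C)[Si](C)(C)Cl
Why: Williamson-type 3-exo-tet closure of the chlorohydrin alkoxide leaves the C3–O bond untouched (configuration retained) and is followed by silylation of the primary alkoxide in the same flask.

Step 11
Reactants: 13 {[(1S)-1-(but-3-yn-1-yl)-2,2-dimethyl-6-methylidenecyclohexyl]oxy}triethylsilane; 20 tert-butyl(dimethyl){(2R)-2-[(2S)-oxiran-2-yl]propoxy}silane
Product: 22 (2R,3R)-1-(tert-butyldimethylsilyloxy)-8-[(1S)-2,2-dimethyl-6-methylidene-1-(triethylsilyloxy)cyclohexyl]-2-methyloct-5-yn-3-ol, via lithium acetylide 21 (not isolated)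
Conditions: 13, n-BuLi, THF, −78 °C; BF3·OEt2; 20, −78 °C
Reagents that add atoms: none
Why: BF3-assisted opening of the terminal epoxide by the lithium acetylide (Yamaguchi–Hirao alkynylation) at the unhindered CH2 forms C4–C5 and leaves the C3 carbinol configuration intact.

Step 12
Reactants: 22 (2R,3R)-1-(tert-butyldimethylsilyloxy)-8-[(1S)-2,2-dimethyl-6-methylidene-1-(triethylsilyloxy)cyclohexyl]-2-methyloct-5-yn-3-ol
Product: 24 (2R,3R,5Z)-1-(tert-butyldimethylsilyloxy)-8-[(1S)-2,2-dimethyl-6-methylidene-1-(triethylsilyloxy)cyclohexyl]-2,6-dimethyloct-5-en-3-ol, via alkenylmagnesium alkoxide 23 (not isolated)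
Conditions: MeMgBr (5 equiv), Fe(acac)3 (15 mol %), THF, −20 °C to rt; H2O quench
Reagents that add atoms: methylmagnesium bromide, C[Mg]Br
Why: Alkoxide-directed iron-catalysed syn-carbomagnesiation of a homopropargylic alcohol places methyl on the distal carbon C6 and magnesium on C5, so protonolysis should give the (Z)-trisubstituted alkene with C4 and C7 cis.

Step 13
Reactants: 24 (2R,3R,5Z)-1-(tert-butyldimethylsilyloxy)-8-[(1S)-2,2-dimethyl-6-methylidene-1-(triethylsilyloxy)cyclohexyl]-2,6-dimethyloct-5-en-3-ol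
Product: 25 the (3R)-methanesulfonate of 24
Conditions: MsCl, Et3N, CH2Cl2, −10 °C
Reagents that add atoms: methanesulfonyl chloride, CS(=O)(=O)Cl
Why: Sulfonate ester formation occurs at oxygen, so no bond to C3 is broken.

Step 14
Reactants: 25 the (3R)-methanesulfonate of 24
Product: 26 (2R,3S,5Z)-1-(tert-butyldimethylsilyloxy)-8-[(1S)-2,2-dimethyl-6-methylidene-1-(triethylsilyloxy)cyclohexyl]-2,6-dimethyloct-5-en-3-yl hydroperoxide
Conditions: 50% aq H2O2 (excess), KOH, MeOH/THF, 0 °C to rt
Reagents that add atoms: hydrogen peroxide, OO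
Why: SN2 displacement of the secondary mesylate by hydroperoxide anion (alkaline perhydrolysis) installs the O–O unit with inversion, which turns (3R) into the (3S) configuration of the target.

Step 15
Reactants: 26 (2R,3S,5Z)-1-(tert-butyldimethylsilyloxy)-8-[(1S)-2,2-dimethyl-6-methylidene-1-(triethylsilyloxy)cyclohexyl]-2,6-dimethyloct-5-en-3-yl hydroperoxide
Product: 28 tert-butyl(dimethyl){(2R)-2-[(3S,6R)-6-{2-[(1S)-2,2-dimethyl-6-methylidene-1-(triethylsilyloxy)cyclohexyl]ethyl}-6-methyl-1,2-dioxan-3-yl]propoxy}silane, via organomercurial 27 (not isolated)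
Conditions: Hg(OAc)2 (1.05 equiv), CH2Cl2, 0 °C; then NaBH4, aq NaOH, 0 °C
Reagents that add atoms: none
Why: In this cycloperoxymercuration–hydridodemercuration, Markovnikov anti 6-endo attack of the hydroperoxide on the mercurinium ion through a chair with the C3 side chain and mercury equatorial forces C7 of the (Z)-alkene axial, which sets (6R) with C7 cis to the C3 substituent, and NaBH4 then replaces mercury by hydrogen through an in-ring radical that is poorly aligned for attack on the O–O bond.

Step 16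
Reactants: 28 tert-butyl(dimethyl){(2R)-2-[(3S,6R)-6-{2-[(1S)-2,2-dimethyl-6-methylidene-1-(triethylsilyloxy)cyclohexyl]ethyl}-6-methyl-1,2-dioxan-3-yl]propoxy}silane
Product: 29 (2R)-2-[(3S,6R)-6-{2-[(1S)-1-hydroxy-2,2-dimethyl-6-methylidenecyclohexyl]ethyl}-6-methyl-1,2-dioxan-3-yl]propan-1-ol
Conditions: HF·pyridine, pyridine, THF, 0 °C to rt
Reagents that add atoms: none
Why: Fluoride-mediated cleavage removes both silyl ethers under buffered conditions that the dialkyl peroxide and the tertiary allylic alcohol should tolerate.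

Step 17
Reactants: 29 (2R)-2-[(3S,6R)-6-{2-[(1S)-1-hydroxy-2,2-dimethyl-6-methylidenecyclohexyl]ethyl}-6-methyl-1,2-dioxan-3-yl]propan-1-ol
Product: 30 (2S)-2-[(3S,6R)-6-{2-[(1S)-1-hydroxy-2,2-dimethyl-6-methylidenecyclohexyl]ethyl}-6-methyl-1,2-dioxan-3-yl]propanoic acid
Conditions: TEMPO (20 mol %), PhI(OAc)2 (2.2 equiv), MeCN/H2O (1:1), rt
Reagents that add atoms: water, O
Why: Oxoammonium oxidation (TEMPO/PhI(OAc)2) in aqueous medium takes only the primary alcohol through the aldehyde hydrate to the acid, the tertiary alcohol, alkene and peroxide being inert and C2 not being epimerised at this pH.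

Step 18
Reactants: 30 (2S)-2-[(3S,6R)-6-{2-[(1S)-1-hydroxy-2,2-dimethyl-6-methylidenecyclohexyl]ethyl}-6-methyl-1,2-dioxan-3-yl]propanoic acid
Product: 31 methyl (2S)-2-[(3S,6R)-6-{2-[(1S)-1-hydroxy-2,2-dimethyl-6-methylidenecyclohexyl]ethyl}-6-methyl-1,2-dioxan-3-yl]propanoate
Conditions: TMSCHN2, toluene/MeOH (4:1), 0 °C
Reagents that add atoms: (trimethylsilyl)diazomethane, C[Si](C)(C)C=[N+]=[N-]
Why: Esterification of the acid with (trimethylsilyl)diazomethane in methanol is neutral and fast, so neither the peroxide (no base-induced Kornblum–DeLaMare cleavage) nor C2 is endangered.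

Compound list
1 | 2,2-dimethylcyclopentane-1,3-dione | CC1(C)C(=O)CCC1=O | starting material
2 | (3R)-3-hydroxy-2,2-dimethylcyclopentan-1-one | CC1(C)[C@H](O)CCC1=O | intermediate
3 | (3R)-2,2-dimethyl-3-(trimethylsilyloxy)cyclopentan-1-one | CC1(C)[C@H](O[Si](C)(C)C)CCC1=O | intermediate
4 | (2-bromoprop-2-en-1-yl)trimethylsilane | C=C(Br)C[Si](C)(C)C | starting material
5 | [3-(trimethylsilyl)prop-1-en-2-yl]lithium | [Li]C(=C)C[Si](C)(C)C | intermediate
6 | lithium (1S,3R)-2,2-dimethyl-3-(trimethylsilyloxy)-1-[3-(trimethylsilyl)prop-1-en-2-yl]cyclopentan-1-olate | C=C(C[Si](C)(C)C)[C@]1([O-])CC[C@@H](O[Si](C)(C)C)C1(C)C.[Li+] | intermediate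
7 | triethyl{[(1S,3R)-2,2-dimethyl-3-(trimethylsilyloxy)-1-[3-(trimethylsilyl)prop-1-en-2-yl]cyclopentyl]oxy}silane | C=C(C[Si](C)(C)C)[C@]1(O[Si](CC)(CC)CC)CC[C@@H](O[Si](C)(C)C)C1(C)C | intermediate
8 | (1R,3S)-2,2-dimethyl-3-(triethylsilyloxy)-3-[3-(trimethylsilyl)prop-1-en-2-yl]cyclopentan-1-ol | C=C(C[Si](C)(C)C)[C@]1(O[Si](CC)(CC)CC)CC[C@@H](O)C1(C)C | intermediate
9 | (1R,3S)-2,2-dimethyl-3-[3-(phenylsulfonyl)prop-1-en-2-yl]-3-(triethylsilyloxy)cyclopentan-1-ol | C=C(CS(=O)(=O)c1ccccc1)[C@]2(O[Si](CC)(CC)CC)CC[C@@H](O)C2(C)C | intermediate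
10 | phenyl vinyl sulfone | C=CS(=O)(=O)c1ccccc1 | starting material
11 | 3-[(1S)-2,2-dimethyl-6-methylidene-4-(phenylsulfonyl)-1-(triethylsilyloxy)cyclohexyl]propanal | C=C1CC(S(=O)(=O)c2ccccc2)CC(C)(C)[C@@]1(O[Si](CC)(CC)CC)CCC=O | intermediate
12 | {[(1S)-1-(but-3-yn-1-yl)-2,2-dimethyl-6-methylidene-4-(phenylsulfonyl)cyclohexyl]oxy}triethylsilane | C=C1CC(S(=O)(=O)c2ccccc2)CC(C)(C)[C@@]1(O[Si](CC)(CC)CC)CCC#C | intermediate
13 | {[(1S)-1-(but-3-yn-1-yl)-2,2-dimethyl-6-methylidenecyclohexyl]oxy}triethylsilane | C=C1CCCC(C)(C)[C@@]1(O[Si](CC)(CC)CC)CCC#C | intermediate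
14 | (4S)-4-benzyl-3-propanoyl-1,3-oxazolidin-2-one | CCC(=O)N1[C@@H](Cc2ccccc2)COC1=O | starting material
15 | chloroacetaldehyde | ClCC=O | starting material
16 | (Z)-dibutylboron enolate of 14 | C/C=C(\OB(CCCC)CCCC)N1[C@@H](Cc2ccccc2)COC1=O | intermediate
17 | (4S)-4-benzyl-3-[(2S,3S)-4-chloro-3-hydroxy-2-methylbutanoyl]-1,3-oxazolidin-2-one | ClC[C@H]([C@H](C)C(=O)N1[C@@H](Cc2ccccc2)COC1=O)O | intermediate
18 | (2R,3S)-4-chloro-2-methylbutane-1,3-diol | ClC[C@H]([C@H](C)CO)O | intermediate
19 | sodium (2R)-2-[(2S)-oxiran-2-yl]propan-1-olate | C[C@H](C[O-])[C@H]1CO1.[Na+] | intermediate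
20 | tert-butyl(dimethyl){(2R)-2-[(2S)-oxiran-2-yl]propoxy}silane | C[C@H](CO[Si](C)(C)C(C)(C)C)[C@H]1CO1 | intermediate
21 | lithium acetylide of 13 | C=C1CCCC(C)(C)[C@@]1(O[Si](CC)(CC)CC)CCC#C[Li] | intermediate
22 | (2R,3R)-1-(tert-butyldimethylsilyloxy)-8-[(1S)-2,2-dimethyl-6-methylidene-1-(triethylsilyloxy)cyclohexyl]-2-methyloct-5-yn-3-ol | C=C1CCCC(C)(C)[C@@]1(O[Si](CC)(CC)CC)CCC#CC[C@H]([C@H](C)CO[Si](C)(C)C(C)(C)C)O | intermediate
23 | C5-bromomagnesio (5Z)-alkene bromomagnesium alkoxide from 22 | C=C1CCCC(C)(C)[C@@]1(O[Si](CC)(CC)CC)CC/C(C)=C([Mg]Br)\C[C@H]([C@H](C)CO[Si](C)(C)C(C)(C)C)O[Mg]Br | intermediate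
24 | (2R,3R,5Z)-1-(tert-butyldimethylsilyloxy)-8-[(1S)-2,2-dimethyl-6-methylidene-1-(triethylsilyloxy)cyclohexyl]-2,6-dimethyloct-5-en-3-ol | C=C1CCCC(C)(C)[C@@]1(O[Si](CC)(CC)CC)CC/C(C)=C\C[C@H]([C@H](C)CO[Si](C)(C)C(C)(C)C)O | intermediate
25 | (3R)-methanesulfonate of 24 | C=C1CCCC(C)(C)[C@@]1(O[Si](CC)(CC)CC)CC/C(C)=C\C[C@H]([C@H](C)CO[Si](C)(C)C(C)(C)C)OS(C)(=O)=O | intermediate
26 | (2R,3S,5Z)-hydroperoxide (C3–OOH) | C=C1CCCC(C)(C)[C@@]1(O[Si](CC)(CC)CC)CC/C(C)=C\C[C@@H]([C@H](C)CO[Si](C)(C)C(C)(C)C)OO | intermediate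
27 | 5-(acetoxymercurio)-1,2-dioxane (mercury equatorial, cis to C7) | C=C1CCCC(C)(C)[C@@]1(O[Si](CC)(CC)CC)CC[C@@]2(C)[C@@H]([Hg]OC(C)=O)C[C@@H]([C@H](C)CO[Si](C)(C)C(C)(C)C)OO2 | intermediate
28 | tert-butyl(dimethyl){(2R)-2-[(3S,6R)-6-{2-[(1S)-2,2-dimethyl-6-methylidene-1-(triethylsilyloxy)cyclohexyl]ethyl}-6-methyl-1,2-dioxan-3-yl]propoxy}silane | C=C1CCCC(C)(C)[C@@]1(O[Si](CC)(CC)CC)CC[C@@]2(C)CC[C@@H]([C@H](C)CO[Si](C)(C)C(C)(C)C)OO2 | intermediate
29 | (2R)-2-[(3S,6R)-6-{2-[(1S)-1-hydroxy-2,2-dimethyl-6-methylidenecyclohexyl]ethyl}-6-methyl-1,2-dioxan-3-yl]propan-1-ol | C=C1CCCC(C)(C)[C@@]1(O)CC[C@@]2(C)CC[C@@H]([C@H](C)CO)OO2 | intermediate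
30 | (2S)-2-[(3S,6R)-6-{2-[(1S)-1-hydroxy-2,2-dimethyl-6-methylidenecyclohexyl]ethyl}-6-methyl-1,2-dioxan-3-yl]propanoic acid | C=C1CCCC(C)(C)[C@@]1(O)CC[C@@]2(C)CC[C@@H]([C@H](C)C(=O)O)OO2 | intermediate
31 | methyl (2S)-2-[(3S,6R)-6-{2-[(1S)-1-hydroxy-2,2-dimethyl-6-methylidenecyclohexyl]ethyl}-6-methyl-1,2-dioxan-3-yl]propanoate | C=C1CCCC(C)(C)[C@@]1(O)CC[C@@]1(C)CC[C@@H]([C@H](C)C(=O)OC)OO1 | target

Total step count: 18. Longest linear sequence: 15 (steps 1–7 and 11–18).

Steps most likely to fail

Step 5. The radical relay may leak in several ways: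
- The α-sulfonyl radical may add to further 10 or close 5-exo.
- The tertiary radical may abstract the aldehydic hydrogen.
- Turnover may stall if the sulfonyl radical reoxidises trivalent cerium too slowly.

In the fallback the two bonds are made one after the other by known reactions, setting out from 9 and coming back at 13. Dual photocatalysis with CeCl3 and 9,10-diphenylanthracene (ring-opening Giese alkylation of cycloalkanols) with 1,1-bis(phenylsulfonyl)ethene should stop at the open-chain bis-sulfone aldehyde F1, because the doubly stabilised radical is reduced and protonated at once. Pd(PPh3)4 and Et3N in THF then ionise the allyl sulfone on zerovalent palladium, and the soft bis-sulfonyl carbanion closes the ring (intramolecular Tsuji–Trost alkylation) to the cyclic gem-disulfone aldehyde F2. Ohira–Bestmann homologation gives the gem-disulfone alkyne F3. Mg in MeOH removes both sulfonyl groups, which reaches 13.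

Step 14. Elimination to the diene and solvolytic participation of the homoallylic double bond may outrun bimolecular substitution at the β-branched secondary centre, and incomplete inversion would erode C3. The fallback sets out from 25 and comes back at 26. Free hydrogen peroxide is replaced by a mono-protected hydroperoxide nucleophile. 2-Methoxypropan-2-yl hydroperoxide (from ozonolysis of 2,3-dimethylbut-2-ene in MeOH) is alkylated by 25 with CsOH·H2O in DMF to the peroxyketal F4. Aqueous acetic acid then unmasks 26.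

Step 15. Three processes threaten this step:
- Poor facial selectivity in the opening of the mercurinium ion.
- Competing capture of divalent mercury by the exocyclic alkene or by O9.
- Opening of the β-peroxy radical during demercuration.

In the fallback both C–O bonds are made by stereospecific substitutions under reagent control, setting out from 25 and coming back at 28. Shi epoxidation (L-fructose-derived ketone, KHSO5, K2CO3, MeCN/dimethoxymethane/buffer, 0 °C) should epoxidise only the trisubstituted alkene to the cis-epoxy mesylate F5. Ethereal H2O2 with catalytic H3PMo12O40 opens it at tertiary C6 with inversion to the hydroperoxy alcohol mesylate F6. KOt-Bu with 18-crown-6 closes the ring by 6-exo-tet displacement of the mesylate (inversion at C3) to the 5-hydroxy-1,2-dioxane F7. 1,1'-Thiocarbonyldiimidazole gives the imidazolylthiocarbonate F8. Bu3SnH with Et3B (Barton–McCombie deoxygenation) removes the extra oxygen, which reaches 28.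

Further compounds
F1 | step 5 | (4S)-5,5-dimethyl-4-[3-(phenylsulfonyl)prop-1-en-2-yl]-7,7-bis(phenylsulfonyl)-4-(triethylsilyloxy)heptanal | C=C(CS(=O)(=O)c1ccccc1)[C@](O[Si](CC)(CC)CC)(CCC=O)C(C)(C)CC(S(=O)(=O)c1ccccc1)S(=O)(=O)c1ccccc1
F2 | step 5 | 3-[(1S)-2,2-dimethyl-6-methylidene-4,4-bis(phenylsulfonyl)-1-(triethylsilyloxy)cyclohexyl]propanal | C=C1CC(S(=O)(=O)c2ccccc2)(S(=O)(=O)c2ccccc2)CC(C)(C)[C@@]1(O[Si](CC)(CC)CC)CCC=O
F3 | step 5 | {[(1S)-1-(but-3-yn-1-yl)-2,2-dimethyl-6-methylidene-4,4-bis(phenylsulfonyl)cyclohexyl]oxy}triethylsilane | C=C1CC(S(=O)(=O)c2ccccc2)(S(=O)(=O)c2ccccc2)CC(C)(C)[C@@]1(O[Si](CC)(CC)CC)CCC#C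
F4 | step 14 | 2-methoxypropan-2-yl peroxyketal of 26 | C=C1CCCC(C)(C)[C@@]1(O[Si](CC)(CC)CC)CC/C(C)=C\C[C@@H]([C@H](C)CO[Si](C)(C)C(C)(C)C)OOC(C)(C)OC
F5 | step 15 | cis-5,6-epoxide of mesylate 25 | C=C1CCCC(C)(C)[C@@]1(O[Si](CC)(CC)CC)CC[C@@]2(C)O[C@H]2C[C@H]([C@H](C)CO[Si](C)(C)C(C)(C)C)OS(C)(=O)=O
F6 | step 15 | 6-hydroperoxy-5-hydroxy mesylate | C=C1CCCC(C)(C)[C@@]1(O[Si](CC)(CC)CC)CC[C@](C)(OO)[C@@H](O)C[C@H]([C@H](C)CO[Si](C)(C)C(C)(C)C)OS(C)(=O)=O
F7 | step 15 | 5-hydroxy derivative of dioxane 28 | C=C1CCCC(C)(C)[C@@]1(O[Si](CC)(CC)CC)CC[C@@]2(C)[C@@H](O)C[C@@H]([C@H](C)CO[Si](C)(C)C(C)(C)C)OO2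
F8 | step 15 | O-(dioxan-5-yl) 1H-imidazole-1-carbothioate of F7 | C=C1CCCC(C)(C)[C@@]1(O[Si](CC)(CC)CC)CC[C@@]2(C)[C@@H](OC(=S)n3ccnc3)C[C@@H]([C@H](C)CO[Si](C)(C)C(C)(C)C)OO2
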